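Numbering the quinone ring C1 (C=O), C2 (OAc), C3 (aryl), C4 (C=O), C5 (H), C6 (aryl), the route rests on cutting C3–C4 and C6–C1. This exploits the hidden twofold repeat of the six-membered ring: the chain aryl carbon/enol carbon/carbonyl carbon occurs twice, as C3–C2–C1 and as C6–C5–C4, each head bonded to the other's tail. In one operation a magnesium-mediated Claisen–Dieckmann dimerisation forms both ring bonds and closes the ring directly at the quinone oxidation level, as the 2,5-dihydroxy-3,6-diarylquinone. Its precursor is methyl 3-[4-(benzyloxy)phenyl]-2-oxopropanoate, enolate donor and ester acceptor in one molecule. Afterwards the surplus C5 oxygen is removed through a mono-triflate, the C2 hydroxyl is acetylated and the benzyl ethers are cleaved.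

Key step: step 3

Remark on the chemistry: the target has no stereocentre (planar, achiral quinone), so the request for a single enantiomer needs no stereocontrol. The one stereocentre that appears on the way (C2 of 4, racemic) is erased by the oxidation in step 2.

Step 1
Reactants: 1 1-(benzyloxy)-4-bromobenzene; 2 methyl oxirane-2-carboxylate (racemic methyl glycidate)
Product: 4 methyl 3-[4-(benzyloxy)phenyl]-2-hydroxypropanoate (racemic), via aryl Grignard reagent 3 (not isolated)
Conditions: Mg, THF, 40 °C; then CuI (10 mol%), 2, THF, −40 → −20 °C; aq. NH4Cl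
Reagents that add atoms: none
Why: Grignard formation followed by copper-catalysed SN2 opening of the glycidic ester at its unsubstituted C3 (organocuprate epoxide opening), which at low temperature should be faster than addition to the ester; the carbinol centre forms racemic from racemic 2 and is removed in step 2.

Step 2
Reactants: 4 methyl 3-[4-(benzyloxy)phenyl]-2-hydroxypropanoate
Product: 5 methyl 3-[4-(benzyloxy)phenyl]-2-oxopropanoate
Conditions: Dess–Martin periodinane (1.1 equiv), CH2Cl2, 0 °C → rt
Reagents that add atoms: none
Why: Dess–Martin oxidation of a secondary α-hydroxy ester to the α-keto ester under neutral conditions that leave the benzyl ether alone; 5 is expected mainly as its (Z)-enol, the form needed in step 3.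

Step 3
Reactants: 5 methyl 3-[4-(benzyloxy)phenyl]-2-oxopropanoate (two molecules)
Product: 7 2,5-dihydroxy-3,6-bis[4-(benzyloxy)phenyl]-1,4-benzoquinone, via acyclic triketo ester 6 (not isolated)
Conditions: Mg(OMe)2 (1.1 equiv per ester), MeOH/toluene, reflux with MeOH distilled off (to 105 °C), Ar; then 2 M HCl
Reagents that add atoms: none
Why: Proposed new method: magnesium methoxide turns both molecules of 5 into chelated (Z)-enolates (enolate O and ester C=O on Mg), so no ketone C=O remains for aldol addition and the Mg-activated ester is the only acceptor; the benzylic enolate carbon of one unit attacks the ester carbon of the other (bond C3–C4), methoxide leaves and removes the new tricarbonyl C–H to give the dienolate of 6. The benzylic enolate carbon C6 of the acceptor unit then attacks the remaining ester carbon C1 in a 6-(enolendo)-exo-trig Dieckmann closure (enolendo, not enolexo, because the C6=C5 enolate bond lies inside the ring being formed), and loss of methoxide plus one more deprotonation gives the magnesium salt of the quinone dianion; the cyclohexane-1,2,4,5-tetraone is only a tautomer of 7, so no oxidant is needed. The closest known reaction types are the alkoxide-mediated head-to-tail Claisen–Dieckmann dimerisation of dialkyl succinates, magnesium methoxide-mediated Claisen cyclisations of polyketo esters and methoxide-induced lactone-to-terphenylquinone rearrangements, with the enzymatic dimerisation of 4-hydroxyphenylpyruvate as the model. No stereocentre is created. The selectivity needed is C-acylation at the ester over aldol addition and over O-acylation: complete pre-enolisation removes the ketone electrophile, the methyl ester makes transesterification degenerate and lets methoxide reopen any enol ester or lactone formed by O-acylation, and the dianion of the doubly vinylogous acid, a bis-chelating ligand for Mg2+, is the thermodynamic sink. Homodimerisation means that no cross-selectivity has to be controlled.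

Step 4
Reactants: 7 2,5-dihydroxy-3,6-bis[4-(benzyloxy)phenyl]-1,4-benzoquinone
Product: 8 2,5-bis[4-(benzyloxy)phenyl]-4-hydroxy-3,6-dioxocyclohexa-1,4-dien-1-yl trifluoromethanesulfonate
Conditions: Tf2O (1.0 equiv), 2,6-lutidine (1.05 equiv), CH2Cl2, −78 °C
Reagents that add atoms: trifluoromethanesulfonic anhydride, O=S(=O)(OS(=O)(=O)C(F)(F)F)C(F)(F)F
Why: Sulfonylation of a vinylogous acid oxygen (enol triflate formation); the four ring oxygens of the monoanion of 7 are interconverted by tautomerism, so any mono-triflation gives the same compound, and the electron-withdrawing triflate lowers the nucleophilicity of the remaining vinylogous carboxylate, so one equivalent of anhydride should stop at 8 (unreacted 7 is recoverable).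

Step 5
Reactants: 8 2,5-bis[4-(benzyloxy)phenyl]-4-hydroxy-3,6-dioxocyclohexa-1,4-dien-1-yl trifluoromethanesulfonate
Product: 9 2-hydroxy-3,6-bis[4-(benzyloxy)phenyl]-1,4-benzoquinone
Conditions: PdCl2(dppf) (5 mol%), Et3SiH (3 equiv), DMF, 60 °C; then 1 M HCl, air
Reagents that add atoms: none
Why: Palladium-catalysed hydrogenolysis of an enol (vinylogous acyl) triflate by oxidative addition into the electron-poor C5–OTf bond, hydride transfer from the silane and C–H reductive elimination; the phosphine-ligated homogeneous catalyst should leave the benzyl ethers alone, and any hydroquinone or silyl ether formed by over-reduction should return to the quinone in the acidic aerobic work-up.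

Step 6
Reactants: 9 2-hydroxy-3,6-bis[4-(benzyloxy)phenyl]-1,4-benzoquinone
Product: 10 2,5-bis[4-(benzyloxy)phenyl]-3,6-dioxocyclohexa-1,4-dien-1-yl acetate
Conditions: Ac2O (3 equiv), NaOAc (0.3 equiv), THF, rt
Reagents that add atoms: acetic anhydride, CC(=O)OC(C)=O
Why: O-acetylation of the vinylogous acid through its acetate-generated anion; acetate keeps acyl transfer reversible, so the more stable para-quinone enol acetate is expected over the ortho-quinone isomer, and the absence of strong acid avoids Thiele–Winter acetoxylation at the free C5 position.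

Step 7
Reactants: 10 2,5-bis[4-(benzyloxy)phenyl]-3,6-dioxocyclohexa-1,4-dien-1-yl acetate
Product: 11 Neonambiquinone A
Conditions: BCl3 (6 equiv), pentamethylbenzene (6 equiv), CH2Cl2, −78 °C; pH 7 buffer
Reagents that add atoms: none
Why: Lewis-acid cleavage of aryl benzyl ethers with BCl3, the benzyl cation being trapped by Friedel–Crafts alkylation of the non-Lewis-basic scavenger pentamethylbenzene; at −78 °C and without nucleophiles the enol acetate and the quinone should survive, and the neutral aqueous quench avoids solvolysis of the acetate.

Compound list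
1 | 1-(benzyloxy)-4-bromobenzene | Brc1ccc(OCc2ccccc2)cc1 | starting material
2 | methyl oxirane-2-carboxylate (racemic methyl glycidate) | COC(=O)C1CO1 | starting material
3 | [4-(benzyloxy)phenyl]magnesium bromide | Br[Mg]c1ccc(OCc2ccccc2)cc1 | intermediate (not isolated)
4 | methyl 3-[4-(benzyloxy)phenyl]-2-hydroxypropanoate (racemic) | COC(=O)C(O)Cc1ccc(OCc2ccccc2)cc1 | intermediate
5 | methyl 3-[4-(benzyloxy)phenyl]-2-oxopropanoate (key-step precursor) | COC(=O)C(=O)Cc1ccc(OCc2ccccc2)cc1 | intermediate
6 | methyl 3,6-bis[4-(benzyloxy)phenyl]-2,4,5-trioxohexanoate (keto form drawn; C3 enolised, no defined configuration) | COC(=O)C(=O)C(c1ccc(OCc2ccccc2)cc1)C(=O)C(=O)Cc1ccc(OCc2ccccc2)cc1 | intermediate (not isolated)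
7 | 2,5-dihydroxy-3,6-bis[4-(benzyloxy)phenyl]-1,4-benzoquinone (key-step product) | OC1=C(c2ccc(OCc3ccccc3)cc2)C(=O)C(O)=C(c2ccc(OCc3ccccc3)cc2)C1=O | intermediate
8 | 2,5-bis[4-(benzyloxy)phenyl]-4-hydroxy-3,6-dioxocyclohexa-1,4-dien-1-yl trifluoromethanesulfonate | OC1=C(c2ccc(OCc3ccccc3)cc2)C(=O)C(OS(=O)(=O)C(F)(F)F)=C(c2ccc(OCc3ccccc3)cc2)C1=O | intermediate
9 | 2-hydroxy-3,6-bis[4-(benzyloxy)phenyl]-1,4-benzoquinone | OC1=C(c2ccc(OCc3ccccc3)cc2)C(=O)C=C(c2ccc(OCc3ccccc3)cc2)C1=O | intermediate
10 | 2,5-bis[4-(benzyloxy)phenyl]-3,6-dioxocyclohexa-1,4-dien-1-yl acetate | CC(=O)OC1=C(c2ccc(OCc3ccccc3)cc2)C(=O)C=C(c2ccc(OCc3ccccc3)cc2)C1=O | intermediate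
11 | Neonambiquinone A, 2,5-bis(4-hydroxyphenyl)-3,6-dioxocyclohexa-1,4-dien-1-yl acetate (achiral) | CC(=O)OC1=C(c2ccc(O)cc2)C(=O)C=C(c2ccc(O)cc2)C1=O | target

Total step count: 7
Longest linear sequence: 7 steps (1 → 4 → 5 → 7 → 8 → 9 → 10 → 11)

Steps most likely to fail

Step 3 (proposed new method). The acylation between two enolate anions may be too slow, or traces of the keto form may drain the monomer through aldol addition and lactonisation before the Claisen manifold is reached. The fallback uses known chemistry and replaces the dimerisation by aryl–quinone cross-coupling. It sets out from the Grignard solution 3 and returns at 7. Solution 3 is quenched with trimethyl borate at −78 °C and hydrolysed with dilute HCl to [4-(benzyloxy)phenyl]boronic acid F1. Bromanil is treated with NaOMe in MeOH to give 2,5-dibromo-3,6-dimethoxy-1,4-benzoquinone F2. A double Suzuki–Miyaura coupling of F2 with two equivalents of F1 (PdCl2(dppf), K2CO3, dioxane/H2O, 80 °C) should give 2,5-bis[4-(benzyloxy)phenyl]-3,6-dimethoxy-1,4-benzoquinone F3. Saponification of its two vinylogous methyl esters (aq. NaOH, dioxane/MeOH; then HCl) should deliver 7.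

Step 5. The hydride source may reduce the quinone, and the quinone may intercept Pd(0), so that triflate hydrogenolysis stalls or the benzyl ethers suffer. The fallback takes the quinone out of play before the reduction. It sets out from 8 and returns at 9. Reductive acetylation of 8 (Zn dust, Ac2O, NaOAc) should give 3,4,6-triacetoxy-2,5-bis[4-(benzyloxy)phenyl]phenyl trifluoromethanesulfonate F4, an ordinary aryl triflate. Palladium-catalysed formate reduction (Pd(OAc)2, dppf, HCO2H, Et3N, DMF, 70 °C) should then give 3,6-bis[4-(benzyloxy)phenyl]benzene-1,2,4-triyl triacetate F5. Hydrolysis of the three acetates with aq. NaOH/MeOH under air, where the hydroxyhydroquinone autoxidises, followed by acidification should give 9.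

Step 7. The enol acetate may be lost by Lewis-acid-assisted acyl cleavage, or chloride may add to the free C5 position of the quinone during debenzylation. The fallback reverses the order of the last two operations. It sets out from 9 and returns at 11. Compound 9, which carries no labile ester, is debenzylated with BCl3/pentamethylbenzene at −78 °C to 2-hydroxy-3,6-bis(4-hydroxyphenyl)-1,4-benzoquinone F6. Only the quinone hydroxyl, a vinylogous carboxylic acid far more acidic than the two phenols, is then ionised and acetylated (NaHCO3 1.0 equiv, Ac2O 1.05 equiv, THF, 0 °C) to give 11.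

Further compounds
F1 | step 3 | [4-(benzyloxy)phenyl]boronic acid | OB(O)c1ccc(OCc2ccccc2)cc1
F2 | step 3 | 2,5-dibromo-3,6-dimethoxy-1,4-benzoquinone | COC1=C(Br)C(=O)C(OC)=C(Br)C1=O
F3 | step 3 | 2,5-bis[4-(benzyloxy)phenyl]-3,6-dimethoxy-1,4-benzoquinone | COC1=C(c2ccc(OCc3ccccc3)cc2)C(=O)C(OC)=C(c2ccc(OCc3ccccc3)cc2)C1=O
F4 | step 5 | 3,4,6-triacetoxy-2,5-bis[4-(benzyloxy)phenyl]phenyl trifluoromethanesulfonate | CC(=O)Oc1c(OC(C)=O)c(-c2ccc(OCc3ccccc3)cc2)c(OC(C)=O)c(OS(=O)(=O)C(F)(F)F)c1-c1ccc(OCc2ccccc2)cc1
F5 | step 5 | 3,6-bis[4-(benzyloxy)phenyl]benzene-1,2,4-triyl triacetate | CC(=O)Oc1c(OC(C)=O)c(-c2ccc(OCc3ccccc3)cc2)c(OC(C)=O)cc1-c1ccc(OCc2ccccc2)cc1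
F6 | step 7 | 2-hydroxy-3,6-bis(4-hydroxyphenyl)-1,4-benzoquinone | OC1=C(c2ccc(O)cc2)C(=O)C=C(c2ccc(O)cc2)C1=O
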